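The target is a 20-membered oxa-cyclophane: a resorcinol ring and a 2,6-dihydroxyphenoxy ring joined by the ether oxygen and by a dodecamethylene bridge (C1–C12, counted from the trioxygenated ring). Because these twelve CH2 carbons carry no heteroatom or stereocentre, a transient alkene there is traceless. The bridge is cut at C9–C10, three carbons from the resorcinol ring. Ring-closing olefin metathesis of an acyclic tri-O-methyl diaryl ether bearing a dec-9-enyl arm on the trioxygenated ring and a but-3-enyl arm on the other closes the macrocycle and forms C9=C10 in one operation; hydrogenation and BBr3 demethylation finish.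

Key step: step 4

Remark: the target has no stereocentre, and a 20-membered ring is too large for configurationally stable planar chirality, so it is a single achiral compound and no stereocontrol is needed.

Step 1
Reactants: 1 1-bromo-3-(bromomethyl)-5-methoxybenzene; 2 allylmagnesium bromide
Product: 3 1-bromo-3-(but-3-en-1-yl)-5-methoxybenzene
Conditions: allylMgBr (1.3 equiv, 1 M in Et2O), THF, 0 °C to rt
Reagents that add atoms: allylmagnesium bromide (2), C=CC[Mg]Br
Why: Grignard alkylation (SN2 displacement) of the benzylic bromide by the very nucleophilic allyl Grignard reagent should be much faster than any Br/Mg exchange at the aryl bromide at 0 °C.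

Step 2
Reactants: 4 1,9-decadiene; 5 9-borabicyclo[3.3.1]nonane (9-BBN); 6 4-bromo-2,6-dimethoxyphenol
Product: 8 4-(dec-9-en-1-yl)-2,6-dimethoxyphenol, via B-(dec-9-en-1-yl)-9-BBN 7 (not isolated)
Conditions: 9-BBN (1.0 equiv, 0.5 M in THF), 1,9-decadiene (4 equiv), THF, 0 °C to rt; then 6 (0.8 equiv), Pd(OAc)2 (3 mol%), SPhos (6 mol%), aq K3PO4 (3 equiv), THF, 65 °C
Reagents that add atoms: 1,9-decadiene (4), C=CCCCCCCC=C
Why: anti-Markovnikov hydroboration of one end of the diene (excess diene suppresses the bis-adduct and consumes all B–H) followed by B-alkyl Suzuki–Miyaura coupling, for which the electron-rich SPhos ligand should allow oxidative addition into the electron-rich bromophenoxide.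

Step 3
Reactants: 3 1-bromo-3-(but-3-en-1-yl)-5-methoxybenzene; 8 4-(dec-9-en-1-yl)-2,6-dimethoxyphenol
Product: 9 2-[3-(but-3-en-1-yl)-5-methoxyphenoxy]-5-(dec-9-en-1-yl)-1,3-dimethoxybenzene
Conditions: CuI (10 mol%), picolinic acid (20 mol%), K3PO4 (2 equiv), DMSO, 90 °C, Ar
Reagents that add atoms: none
Why: ligand-accelerated Ullmann diaryl ether synthesis, in which the picolinate–copper system is suited to 2,6-disubstituted, electron-rich phenols and leaves isolated terminal alkenes untouched.

Step 4
Reactants: 9 2-[3-(but-3-en-1-yl)-5-methoxyphenoxy]-5-(dec-9-en-1-yl)-1,3-dimethoxybenzene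
Product: 10 macrocyclic alkene, the tri-O-methyl ether of the 9,10-didehydro target (C9=C10 in the bridge, E/Z mixture)
Conditions: Grubbs II (2 × 5 mol%), 1,4-benzoquinone (10 mol%), CH2Cl2 (1 mM), 40 °C, Ar sparge
Reagents that add atoms: none
Why: The ruthenium alkylidene adds to one terminal alkene ([2+2], cycloreversion, loss of ethylene) and the chain-bound alkylidene so formed engages the second terminal alkene intramolecularly through a second metallacyclobutane, so that C9=C10 forms and the ring closes in one catalytic cycle driven by escape of ethylene. The closest known reaction type is macrocyclic ring-closing olefin metathesis of an α,ω-diene. The one ring closed is the 20-membered macrocycle (12 bridge carbons, 4 atoms of the trioxygenated ring, the ether oxygen and 3 atoms of the other ring), formed end-to-end by macrocyclisation without built-in strain, since the twelve-carbon tether spans the para and meta attachment points comfortably. No stereocentre is created, and the E/Z mixture at the new alkene is irrelevant because step 5 saturates it. The step needs ring closure to win over acyclic diene metathesis oligomerisation and needs the alkenes not to migrate (migration would lead to ring-contracted homologues). High dilution with removal of ethylene should secure the first, and the substrate secures the second because both alkenes are unhindered monosubstituted Type I olefins, at least two CH2 groups away from the arenes and free of chelating heteroatoms, with benzoquinone added to quench Ru–H species.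

Step 5
Reactants: 10 macrocyclic alkene (E/Z mixture)
Product: 11 tri-O-methyl ether of the target (saturated macrocycle)
Conditions: H2 (1 atm), 10% Pd/C, EtOAc, rt
Reagents that add atoms: none
Why: heterogeneous catalytic hydrogenation should saturate the disubstituted alkene of either geometry, while aryl methyl ethers and the diaryl ether are inert at 1 atm and rt.

Step 6
Reactants: 11 tri-O-methyl ether of the target
Product: 12 target macrocycle (CNP0314249.0)
Conditions: BBr3 (6 equiv), CH2Cl2, −78 °C to rt; then MeOH, H2O, 0 °C
Reagents that add atoms: none
Why: Lewis-acid cleavage of aryl methyl ethers (O–B complexation, then SN2 attack of bromide on methyl) should remove all three methyl groups, while the diaryl ether has no sp3 carbon to attack and survives.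

Compound list
1 | 1-bromo-3-(bromomethyl)-5-methoxybenzene | COc1cc(Br)cc(CBr)c1 | starting material
2 | allylmagnesium bromide | C=CC[Mg]Br | starting material
3 | 1-bromo-3-(but-3-en-1-yl)-5-methoxybenzene | COc1cc(Br)cc(CCC=C)c1 | intermediate
4 | 1,9-decadiene | C=CCCCCCCC=C | starting material
5 | 9-borabicyclo[3.3.1]nonane (9-BBN) | B1C2CCCC1CCC2 | starting material
6 | 4-bromo-2,6-dimethoxyphenol | COc1cc(Br)cc(OC)c1O | starting material
7 | B-(dec-9-en-1-yl)-9-BBN | C=CCCCCCCCCB1C2CCCC1CCC2 | intermediate
8 | 4-(dec-9-en-1-yl)-2,6-dimethoxyphenol | COc1cc(CCCCCCCCC=C)cc(OC)c1O | intermediate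
9 | 2-[3-(but-3-en-1-yl)-5-methoxyphenoxy]-5-(dec-9-en-1-yl)-1,3-dimethoxybenzene | COc1cc(CCC=C)cc(Oc2c(OC)cc(CCCCCCCCC=C)cc2OC)c1 | intermediate
10 | macrocyclic alkene, tri-O-methyl ether of the 9,10-didehydro target (E/Z mixture at C9=C10) | COc1cc2cc(c1)Oc1c(OC)cc(cc1OC)CCCCCCCCC=CCC2 | intermediate
11 | tri-O-methyl ether of the target (saturated 20-membered macrocycle) | COc1cc2cc(c1)Oc1c(OC)cc(cc1OC)CCCCCCCCCCCC2 | intermediate
12 | target macrocycle, CNP0314249.0 (achiral) | Oc1cc2cc(c1)Oc1c(O)cc(cc1O)CCCCCCCCCCCC2 | target

Total step count: 6. Longest linear sequence: 5 steps (step 2, or step 1, then steps 3 to 6).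

Steps most likely to fail

Step 4 (ring-closing metathesis). The closure may lose to intermolecular metathesis (oligomers and cyclodimers), and Ru–H-mediated alkene migration before closure may lead to ring-contracted products. The fallback forms the same C9=C10 bond by reductive carbonyl coupling. It sets out from 9: Lemieux–Johnson cleavage of both terminal alkenes (OsO4 cat., NaIO4, 2,6-lutidine, dioxane/H2O, rt) should give the dialdehyde 9-{3,5-dimethoxy-4-[3-methoxy-5-(3-oxopropyl)phenoxy]phenyl}nonanal F1. Intramolecular McMurry coupling (TiCl3, Zn–Cu, DME, reflux, syringe-pump addition) should then close the ring between the two aldehyde carbons and come back to the route at 10.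

Step 3 (Ullmann etherification). C–O bond formation at the doubly ortho-substituted phenoxide may be slow at copper, so that protodebromination of the aryl bromide and oxidative decomposition of the electron-rich phenol at 90 °C take over. The fallback uses a room-temperature oxidative coupling with a boron partner. It sets out from 3: Br/Li exchange and borylation (n-BuLi, THF, −78 °C; B(OiPr)3; aq HCl) should give [3-(but-3-en-1-yl)-5-methoxyphenyl]boronic acid F2. Chan–Lam–Evans coupling of F2 with 8 (Cu(OAc)2, pyridine, Et3N, 4 Å MS, CH2Cl2, air, rt) should come back to the route at 9.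

Step 2 (hydroboration and B-alkyl Suzuki coupling on the free phenol). Oxidative addition into the bromophenoxide may be too slow, so that protodeboronation and β-hydride elimination of the alkyl–palladium species consume the borane. The fallback masks the phenol. It sets out from 6: MOMCl and iPr2NEt in CH2Cl2 should give 5-bromo-1,3-dimethoxy-2-(methoxymethoxy)benzene F3. B-alkyl Suzuki coupling of F3 with 7 (PdCl2(dppf), K3PO4, THF/DMF/H2O, 60 °C) should give 5-(dec-9-en-1-yl)-1,3-dimethoxy-2-(methoxymethoxy)benzene F4. Acetal cleavage (HCl, MeOH, rt) should come back to the route at 8.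

Further compounds
F1 | step 4 | 9-{3,5-dimethoxy-4-[3-methoxy-5-(3-oxopropyl)phenoxy]phenyl}nonanal | COc1cc(CCC=O)cc(Oc2c(OC)cc(CCCCCCCCC=O)cc2OC)c1
F2 | step 3 | [3-(but-3-en-1-yl)-5-methoxyphenyl]boronic acid | COc1cc(CCC=C)cc(B(O)O)c1
F3 | step 2 | 5-bromo-1,3-dimethoxy-2-(methoxymethoxy)benzene | COCOc1c(OC)cc(Br)cc1OC
F4 | step 2 | 5-(dec-9-en-1-yl)-1,3-dimethoxy-2-(methoxymethoxy)benzene | COCOc1c(OC)cc(CCCCCCCCC=C)cc1OC
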